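## Retrosynthetic overview

1. Jaspaquinol ⇐ its hydroquinone dimethyl ether (oxidative demethylation, then reduction, last) ⇐ Pd(PPh3)4-catalysed benzylation of an (E)-alkenylalane with 2,5-dimethoxybenzyl chloride.
2. The alkenylalane ⇐ Cp2ZrCl2-catalysed syn-methylalumination of a terminal enyne ⇐ a (4E)-γ,δ-unsaturated ester (ester → aldehyde → alkyne, one carbon added).
3. Key disconnection: the vinyl–CH2 bond between the two isoprene units (C5–C6 of the side chain), made by Pd(PPh3)4-catalysed coupling of an (E)-alkenyl iodide with the zinc homoenolate of ethyl propanoate, the ester β-carbon serving as the nucleophile.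
4. The (E)-alkenyl iodide ⇐ methylalumination–iodination of a butynylcyclohexene ⇐ dihydro-β-ionone (methyl ketone → terminal alkyne).
5. Rings: none is built. The trimethylcyclohexene ring comes intact from dihydro-β-ionone and the arene from the benzyl chloride; both E alkenes come from syn-carbometalation.

Assumption: the target has no stereocentre, so "single enantiomer" is read as the single (2E,6E) isomer; the two alkene geometries are the only stereochemical elements.

## Route

Step 1
Reactants: 1 dihydro-β-ionone [4-(2,6,6-trimethylcyclohex-1-en-1-yl)butan-2-one]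
Product: 3 terminal alkyne 2-(but-3-yn-1-yl)-1,3,3-trimethylcyclohex-1-ene, via enol phosphate 2 (not isolated)
Conditions: LiN(i-Pr)2 (1.1 equiv), THF, −78 °C; ClP(O)(OEt)2, −78 °C → rt; then LiN(i-Pr)2 (2.3 equiv), −78 °C → rt; H2O
Reagents that add atoms: none
Why: Negishi methyl-ketone-to-alkyne synthesis: kinetic deprotonation at the methyl group at −78 °C gives the terminal enolate, O-phosphorylation gives enol phosphate 2, and base-induced beta-elimination of diethyl phosphate (E2) delivers the terminal alkyne, the tetrasubstituted ring alkene being inert and no stereo-element being created.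

Step 2
Reactants: 3 2-(but-3-yn-1-yl)-1,3,3-trimethylcyclohex-1-ene
Product: 5 alkenyl iodide 2-[(3E)-4-iodo-3-methylbut-3-en-1-yl]-1,3,3-trimethylcyclohex-1-ene, via vinylalane 4 (not isolated)
Conditions: AlMe3 (2.0 equiv), Cp2ZrCl2 (0.2 equiv), CH2Cl2, rt, 12 h; then I2, THF, −30 → 0 °C
Reagents that add atoms: trimethylaluminium, C[Al](C)C; iodine, II
Why: Negishi Cp2ZrCl2-catalysed carboalumination: Me–Al adds syn across the terminal alkyne with methyl at the internal carbon (about 95:5 regioselectivity), and iodinolysis of the C–Al bond occurs with retention, so the trisubstituted alkene is fixed as E.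

Step 3
Reactants: 5 2-[(3E)-4-iodo-3-methylbut-3-en-1-yl]-1,3,3-trimethylcyclohex-1-ene; 6 ethyl 3-iodopropanoate
Product: 8 ethyl (4E)-5-methyl-7-(2,6,6-trimethylcyclohex-1-en-1-yl)hept-4-enoate, via zinc homoenolate 7 (not isolated)
Conditions: 6, Zn dust, LiCl, THF, 40 °C; then 5, Pd(PPh3)4 (5 mol %), THF/NMP, 50 °C
Reagents that add atoms: none
Why: Negishi cross-coupling of a zinc homoenolate: zinc insertion turns the beta-carbon of the propanoate, an acceptor position in acrylate chemistry, into a chelation-stabilised nucleophile that is joined to the iodide-bearing alkenyl carbon, and oxidative addition, transmetalation and reductive elimination at palladium all retain configuration, so the E geometry of 5 is transferred intact while the ester is tolerated.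

Step 4
Reactants: 8 ethyl (4E)-5-methyl-7-(2,6,6-trimethylcyclohex-1-en-1-yl)hept-4-enoate
Product: 10 enyne 1,3,3-trimethyl-2-[(3E)-3-methyloct-3-en-7-yn-1-yl]cyclohex-1-ene, via aldehyde 9 (not isolated)
Conditions: i-Bu2AlH (1.1 equiv), CH2Cl2, −78 °C; then MeOH, K2CO3, dimethyl (1-diazo-2-oxopropyl)phosphonate, 0 °C → rt; aq. potassium sodium tartrate
Reagents that add atoms: dimethyl (1-diazo-2-oxopropyl)phosphonate, COP(=O)(OC)C(=[N+]=[N-])C(C)=O
Why: One-pot partial reduction and Seyferth–Gilbert homologation in its Ohira–Bestmann form: the tetrahedral aluminium hemiacetal formed at −78 °C prevents over-reduction and releases aldehyde 9 on adding methanol, and the diazomethylphosphonate anion generated by methanolysis of the reagent converts the aldehyde into the terminal alkyne under mild base that does not touch the E alkene.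

Step 5
Reactants: 10 1,3,3-trimethyl-2-[(3E)-3-methyloct-3-en-7-yn-1-yl]cyclohex-1-ene; 11 2,5-dimethoxybenzyl chloride [2-(chloromethyl)-1,4-dimethoxybenzene]
Product: 13 dimethyl ether 2-[(2E,6E)-3,7-dimethyl-9-(2,6,6-trimethylcyclohex-1-en-1-yl)nona-2,6-dien-1-yl]-1,4-dimethoxybenzene, via dienylalane 12 (not isolated)
Conditions: AlMe3 (2.0 equiv), Cp2ZrCl2 (0.2 equiv), CH2Cl2, rt; volatiles removed; then 11, Pd(PPh3)4 (3 mol %), THF, rt
Reagents that add atoms: trimethylaluminium, C[Al](C)C
Why: A second Cp2ZrCl2-catalysed syn-carboalumination sets the E geometry of the new trisubstituted alkene, and the resulting alkenylalane undergoes Pd(PPh3)4-catalysed alkenyl–benzyl cross-coupling (Negishi type) at the benzylic chloride with retention at the alkenyl carbon, the isolated alkenes being inert to AlMe3.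

Step 6
Reactants: 13 2-[(2E,6E)-3,7-dimethyl-9-(2,6,6-trimethylcyclohex-1-en-1-yl)nona-2,6-dien-1-yl]-1,4-dimethoxybenzene
Product: 15 jaspaquinol, via quinone 14 (not isolated)
Conditions: (NH4)2Ce(NO3)6 (2.5 equiv), MeCN/H2O, 0 °C; then aq. Na2S2O4, Et2O, rt, under Ar
Reagents that add atoms: water, O
Why: Oxidative demethylation of a hydroquinone dimethyl ether by (NH4)2Ce(NO3)6 proceeds through the arene radical cation, which is trapped by water (the quinone oxygens come from water, the methyl groups leave as methanol) faster than the isolated alkenes are oxidised, and Na2S2O4 then reduces the benzoquinone to the hydroquinone without affecting either E alkene.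

## Compound list

1 | dihydro-β-ionone, 4-(2,6,6-trimethylcyclohex-1-en-1-yl)butan-2-one | CC1=C(CCC(C)=O)C(C)(C)CCC1 | starting material
2 | diethyl 4-(2,6,6-trimethylcyclohex-1-en-1-yl)but-1-en-2-yl phosphate (enol phosphate) | CC1=C(CCC(=C)OP(=O)(OCC)OCC)C(C)(C)CCC1 | intermediate
3 | 2-(but-3-yn-1-yl)-1,3,3-trimethylcyclohex-1-ene | CC1=C(CCC#C)C(C)(C)CCC1 | intermediate
4 | dimethyl[(1E)-2-methyl-4-(2,6,6-trimethylcyclohex-1-en-1-yl)but-1-en-1-yl]alumane | CC1=C(CC/C(C)=C/[Al](C)C)C(C)(C)CCC1 | intermediate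
5 | 2-[(3E)-4-iodo-3-methylbut-3-en-1-yl]-1,3,3-trimethylcyclohex-1-ene | CC1=C(CC/C(C)=C/I)C(C)(C)CCC1 | intermediate
6 | ethyl 3-iodopropanoate | CCOC(=O)CCI | starting material
7 | (3-ethoxy-3-oxopropyl)zinc iodide (zinc homoenolate of ethyl propanoate) | CCOC(=O)CC[Zn]I | intermediate
8 | ethyl (4E)-5-methyl-7-(2,6,6-trimethylcyclohex-1-en-1-yl)hept-4-enoate | CC1=C(CC/C(C)=C/CCC(=O)OCC)C(C)(C)CCC1 | intermediate
9 | (4E)-5-methyl-7-(2,6,6-trimethylcyclohex-1-en-1-yl)hept-4-enal | CC1=C(CC/C(C)=C/CCC=O)C(C)(C)CCC1 | intermediate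
10 | 1,3,3-trimethyl-2-[(3E)-3-methyloct-3-en-7-yn-1-yl]cyclohex-1-ene | CC1=C(CC/C(C)=C/CCC#C)C(C)(C)CCC1 | intermediate
11 | 2,5-dimethoxybenzyl chloride, 2-(chloromethyl)-1,4-dimethoxybenzene | COc1ccc(OC)c(CCl)c1 | starting material
12 | [(1E,5E)-2,6-dimethyl-8-(2,6,6-trimethylcyclohex-1-en-1-yl)octa-1,5-dien-1-yl]dimethylalumane | CC1=C(CC/C(C)=C/CC/C(C)=C/[Al](C)C)C(C)(C)CCC1 | intermediate
13 | 2-[(2E,6E)-3,7-dimethyl-9-(2,6,6-trimethylcyclohex-1-en-1-yl)nona-2,6-dien-1-yl]-1,4-dimethoxybenzene | CC1=C(CC/C(C)=C/CC/C(C)=C/Cc2cc(OC)ccc2OC)C(C)(C)CCC1 | intermediate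
14 | 2-[(2E,6E)-3,7-dimethyl-9-(2,6,6-trimethylcyclohex-1-en-1-yl)nona-2,6-dien-1-yl]cyclohexa-2,5-diene-1,4-dione | CC1=C(CC/C(C)=C/CC/C(C)=C/CC2=CC(=O)C=CC2=O)C(C)(C)CCC1 | intermediate
15 | jaspaquinol, 2-[(2E,6E)-3,7-dimethyl-9-(2,6,6-trimethylcyclohex-1-en-1-yl)nona-2,6-dien-1-yl]benzene-1,4-diol | CC1=C(CC/C(C)=C/CC/C(C)=C/Cc2cc(O)ccc2O)C(C)(C)CCC1 | target

## Step count and risks

Total steps: 6. Longest linear sequence: 6 (1 → 3 → 5 → 8 → 10 → 13 → 15).

The three steps most likely to fail are 3, 4 and 5.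

Step 3, the homoenolate coupling: the ester-chelated C–Zn bond of 7 transmetalates slowly, so protodezincation of 7 or reduction of the hindered iodide 5 may compete. The fallback sets out from 5 and rejoins the route at 9. It replaces the ester homoenolate by a more nucleophilic, acetal-masked aldehyde homoenolate. Commercial 2-(2-bromoethyl)-1,3-dioxolane and Mg (THF, below 30 °C) give the Grignard reagent [2-(1,3-dioxolan-2-yl)ethyl]magnesium bromide F1. This is coupled with 5 under Fe(acac)3 catalysis (5 mol %, THF/NMP, 0 °C, a stereoretentive alkyl–alkenyl Kumada-type coupling) to give the acetal 2-[(3E)-4-methyl-6-(2,6,6-trimethylcyclohex-1-en-1-yl)hex-3-en-1-yl]-1,3-dioxolane F2. Mild hydrolysis (AcOH/H2O/THF, 45 °C) gives aldehyde 9, now isolated, which is taken to 10 by the Ohira–Bestmann half of step 4.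

Step 4, the one-pot ester-to-alkyne conversion: over-reduction to the alcohol, or an aluminium hemiacetal that does not collapse cleanly, would lower the yield. The fallback sets out from 8 and rejoins at 10 through discrete redox steps and a different alkyne synthesis. LiAlH4 (Et2O, 0 °C) reduces 8 fully to the alcohol (4E)-5-methyl-7-(2,6,6-trimethylcyclohex-1-en-1-yl)hept-4-en-1-ol F3. Dess–Martin periodinane (CH2Cl2, NaHCO3) gives isolated 9. CBr4/PPh3 (CH2Cl2, 0 °C) then gives the dibromoalkene 2-[(3E)-8,8-dibromo-3-methylocta-3,7-dien-1-yl]-1,3,3-trimethylcyclohex-1-ene F4. Finally n-BuLi (2.2 equiv, THF, −78 °C; H2O) effects the Corey–Fuchs rearrangement to 10.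

Step 5, the alkenylalane benzylation: residual AlMe3 may transfer methyl to the benzylic chloride, or the electron-rich chloride 11 may self-condense. The fallback sets out from 10 and rejoins at 13 with the roles of the partners inverted. The alane 12 is quenched with I2 to the dienyl iodide 2-[(3E,7E)-8-iodo-3,7-dimethylocta-3,7-dien-1-yl]-1,3,3-trimethylcyclohex-1-ene F5. Separately, 11 is converted by Zn dust/LiCl (THF, rt) into (2,5-dimethoxybenzyl)zinc chloride F6. Negishi coupling of the two (Pd(PPh3)4 5 mol %, THF, rt) gives 13.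

## Further compounds

F1 | step 3 | [2-(1,3-dioxolan-2-yl)ethyl]magnesium bromide | Br[Mg]CCC1OCCO1
F2 | step 3 | 2-[(3E)-4-methyl-6-(2,6,6-trimethylcyclohex-1-en-1-yl)hex-3-en-1-yl]-1,3-dioxolane | CC1=C(CC/C(C)=C/CCC2OCCO2)C(C)(C)CCC1
F3 | step 4 | (4E)-5-methyl-7-(2,6,6-trimethylcyclohex-1-en-1-yl)hept-4-en-1-ol | CC1=C(CC/C(C)=C/CCCO)C(C)(C)CCC1
F4 | step 4 | 2-[(3E)-8,8-dibromo-3-methylocta-3,7-dien-1-yl]-1,3,3-trimethylcyclohex-1-ene | CC1=C(CC/C(C)=C/CCC=C(Br)Br)C(C)(C)CCC1
F5 | step 5 | 2-[(3E,7E)-8-iodo-3,7-dimethylocta-3,7-dien-1-yl]-1,3,3-trimethylcyclohex-1-ene | CC1=C(CC/C(C)=C/CC/C(C)=C/I)C(C)(C)CCC1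
F6 | step 5 | (2,5-dimethoxybenzyl)zinc chloride | COc1ccc(OC)c(C[Zn]Cl)c1
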